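The constants used here were set for the occasion; the result is computed.

Count the amounts first: 0.053 M starting material, 0.106 M reagent, 0.26 mM free catalyst. Starting material is less than the reagent, so it is the limiting reagent, and each catalyst must turn 204 times to finish it.

    catalyst intermediate C ⇌ catalyst intermediate D (K1 = 5.90, k1 = 0.143 s⁻¹, Ea1 = 75.0 kJ mol⁻¹, ΔH1 = 16.0 kJ mol⁻¹)
    reagent + catalyst intermediate B → catalyst intermediate C (k2 = 1.05 M⁻¹ s⁻¹, Ea2 = 60.0 kJ mol⁻¹)
    starting material + free catalyst → catalyst intermediate A (k3 = 0.375 M⁻¹ s⁻¹, Ea3 = 60.0 kJ mol⁻¹)
    catalyst intermediate D → free catalyst + target (k4 = 0.134 s⁻¹, Ea4 = 73.0 kJ mol⁻¹)
    catalyst intermediate A → catalyst intermediate B (k5 = 0.136 s⁻¹, Ea5 = 71.0 kJ mol⁻¹)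
    (constants at 20 °C)

in all of them: starting material 0.053 M; reagent 0.106 M; free catalyst 0.26 mM; time 80 min
- west: temperature 0 °C
- north-west: at 40 °C until 40 min, from then on at 0 °C
- south-west: temperature 20 °C
- east: temperature 40 °C

- the flask that comes out highest in amount of target, in percent of the starting material charged, or "all alike" when all lie within 1.5 percentage points (west / north-west / south-west / east / all alike)
- target at the end, in percent of the starting material charged, west
- target at the end, in percent of the starting material charged, north-west
- target at the end, in percent of the starting material charged, south-west
- target at the end, in percent of the starting material charged, east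

- all constants are for 20 °C and move with temperature by the activation energies and enthalpies

Take east and ask where a turn spends its time. Write f for the fraction of the starting material left. Take the reciprocal of the capture constant times the catalyst charged: east has 35.5 min, the capture time. At the charge, capture costs 10.4 s per turn, and this cost grows as f shrinks. The remaining steps cost 1.14 s from catalyst intermediate A to B, 2.49 s for the reagent step, with reagent taken at its mean, and 2.20 s from catalyst intermediate C through D to free catalyst. Together that is 5.84 s, so at the charge capture takes longer than the rest, but the rest is of like size and stays in the sum.

Next ask how far east gets. Add up the turns. The capture costs, rising as f thins, sum to the capture time times the natural log of one over f. The fixed costs sum to a tail of 19.8 min times the fraction consumed. Set that sum equal to 80 min and solve by substitution. Without the tail, f is 0.105; put the tail back and f is 0.173; once more and it is 0.167. The catalyst can hold 0.00491 of the charge, so I commit to 0.833 target in east.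

Last, ask who can beat it. The scheme shows no branch off the cycle. East has the shortest capture time, against 171 min in south-west and 1040 min in west. North-west keeps east's capture time for 40 min, then takes west's, which is longer, so I expect east to come out highest.

The forecast also names east, on the grounds of “no loss pathway to penalise heat”. It gives 3.9% for west, 57.5% for north-west, 25.7% for south-west and 83.2% for east.

The simulation gives east as highest, with 3.90% in west, 57.4% in north-west, 25.8% in south-west and 83.3% in east.

In east, the step from catalyst intermediate A to B had half its turnover up to 80.0 min behind it by 26.8 min, and at 26.8 min catalyst intermediate A was made as fast as it was used, each step taken net, at a ratio of 1.00. At 80.0 min, east holds free catalyst, the resting state, at 90.6% of the catalyst charged, with 16.6% starting material and 58.3% of the reagent left. The half-life of starting material by capture at that time stands at 27 min; ln(2) times the capture time, divided by that free share, gives 27.2 min.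

Now take the neighbour of east charged with 0.021 M starting material, which has 5.05 equiv reagent. Its capture time stays 35.5 min, but its tail shrinks to 7.29 min, so the same substitution leaves f at 0.126. The simulation leaves 12.6% starting material and gives 87.4% target.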